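## Retrosynthetic overview
1. The C4–OH comes last, by SeO2 allylic hydroxylation of the 3‑methylidene oxepane. C2–CH2Br comes from CH2OH (Appel) and C3=CH2 from a C3 ketone (titanium methylenation).
2. The C2 side‑chain carbon and the C3 oxygen come from an ε‑lactone: ketene acetal phosphate, Pd methoxycarbonylation, then hydroboration of the cyclic enol ether (sets C2).
3. The oxepane and its tertiary C9a–O bond come from Baeyer–Villiger ring expansion of a trans‑1‑decalone, in which the quaternary carbon migrates with retention.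
4. The equatorial C7–Br comes from Appel inversion of the axial alcohol. The gem‑dimethyl group and trans fusion come from Kirk–Petrow thiomethylation and Li/NH3 reductive methylation.
5. The decalin is Wieland–Miescher ketone (organocatalytic aldol sets the quaternary carbon; a ketoreductase then differentiates the carbonyls and raises the ee). Ring order: dione ring (bought), then the future bromocyclohexane ring (annulation), then the oxepane (expansion of the dione ring).

Assumption: the SMILES is read as (2R,4R,5aS,7S,9aS)-7-bromo-2-(bromomethyl)-6,6,9a-trimethyl-3-methylidenedecahydro-1-benzoxepin-4-ol. Bicyclic ethers carry 1‑benzoxepine locants. Decalins carry Wieland–Miescher locants (C1 oxygenated, C4a–H, C5 gem‑dimethyl, C6, C8a–CH3).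

## Route

Step 1
Reactants: 1 2-methylcyclohexane-1,3-dione; 2 methyl vinyl ketone
Product: 3 2-methyl-2-(3-oxobutyl)cyclohexane-1,3-dione
Conditions: Et3N (1 mol %), neat, rt
Reagents that add atoms: none
Why: Base-catalysed Michael addition of the acidic 1,3-dione to the enone gives the achiral, prochiral triketone cleanly.

Step 2
Reactants: 3 2-methyl-2-(3-oxobutyl)cyclohexane-1,3-dione
Product: 4 (S)-Wieland–Miescher ketone
Conditions: N-Ts-(Sa)-binam-L-prolinamide (2 mol %), PhCO2H (1 mol %), neat, rt, 5 d
Reagents that add atoms: none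
Why: In this Hajos–Parrish–Eder–Sauer–Wiechert reaction (enamine-catalysed intramolecular aldol condensation) the catalyst-bound enamine attacks one of the two enantiotopic ring carbonyls and sets the quaternary C8a as S in about 95 % ee.

Step 3
Reactants: 4 (S)-Wieland–Miescher ketone
Product: 5 (1S,8aS)-1-hydroxy-8a-methyl-1,2,3,4,8,8a-hexahydronaphthalen-6(7H)-one
Conditions: ketoreductase (NADPH-dependent carbonyl reductase of the Torulaspora delbrueckii type), NADP+ (cat.), i-PrOH (10 % v/v), phosphate buffer pH 7, 30 °C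
Reagents that add atoms: none
Why: This biocatalytic carbonyl reduction by a ketoreductase accepts only the isolated C1 ketone and only the (S)-enantiomer, delivering hydride anti to the angular methyl (C1 = S), so it differentiates the two carbonyls and leaves residual (R)-4 behind (>99 % ee).

Step 4
Reactants: 5 (1S,8aS)-1-hydroxy enone
Product: 6 (1S,8aS)-1-[(tert-butyldimethylsilyl)oxy]-8a-methyl-1,2,3,4,8,8a-hexahydronaphthalen-6(7H)-one
Conditions: TBSCl, imidazole, DMF, rt
Reagents that add atoms: tert-butyldimethylsilyl chloride, CC(C)(C)[Si](C)(C)Cl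
Why: Standard silyl ether protection gives a group that survives amine/thiol heating, Li/NH3, Selectride and Appel conditions.

Step 5
Reactants: 6 TBS-protected hydroxy enone
Product: 7 (1S,8aS)-1-[(tert-butyldimethylsilyl)oxy]-8a-methyl-5-[(phenylsulfanyl)methyl]-1,2,3,4,8,8a-hexahydronaphthalen-6(7H)-one
Conditions: PhSH, 37 % aq. HCHO, Et3N, EtOH, reflux, 2–3 d
Reagents that add atoms: formaldehyde, C=O; thiophenol, Sc1ccccc1
Why: The Kirk–Petrow thiomethylation functionalises only the α-carbon (C5) of the enone through its dienol and installs the first of the two C5 methyl carbons in masked form.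

Step 6
Reactants: 7 5-(phenylsulfanylmethyl) enone
Product: 9 (1S,4aR,8aS)-1-[(tert-butyldimethylsilyl)oxy]-5,5,8a-trimethyl-trans-decalin-6-one, via lithium enolate 8 (not isolated)
Conditions: Li, NH3(l)/THF, t-BuOH (2 equiv), −78 → −33 °C; then MeI, −33 °C → rt
Reagents that add atoms: iodomethane, CI
Why: In this Birch-type dissolving-metal reductive alkylation the C–S bond is cleaved, the enone is reduced with axial protonation at C4a anti to the angular methyl (trans fusion), and the regiodefined C5 enolate is methylated to the gem-dimethyl ketone.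

Step 7
Reactants: 9 trans-decalin-6-one
Product: 10 (1S,4aS,6R,8aS)-1-[(tert-butyldimethylsilyl)oxy]-5,5,8a-trimethyl-trans-decalin-6-ol (6-OH axial)
Conditions: L-Selectride, THF, −78 → 0 °C; then NaOH, H2O2, 0 °C
Reagents that add atoms: none
Why: Sterically controlled hydride reduction with the bulky trialkylborohydride proceeds by equatorial attack and gives the axial (6R) alcohol, as for 4,4-dimethyl-3-keto terpenoid A rings.

Step 8
Reactants: 10 axial decalin-6-ol
Product: 11 (1S,4aR,6S,8aS)-6-bromo-1-[(tert-butyldimethylsilyl)oxy]-5,5,8a-trimethyl-trans-decalin (Br equatorial)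
Conditions: CBr4, PPh3, toluene, 0 → 70 °C
Reagents that add atoms: carbon tetrabromide, BrC(Br)(Br)Br
Why: The Appel reaction displaces the axial oxyphosphonium group by bromide with SN2 inversion in a non-ionising medium, giving the equatorial (6S) neopentyl bromide on a simple, early intermediate.

Step 9
Reactants: 11 bromo silyl ether
Product: 12 (1S,4aR,6S,8aS)-6-bromo-5,5,8a-trimethyl-trans-decalin-1-ol
Conditions: 48 % aq. HF, MeCN, rt
Reagents that add atoms: none
Why: Acidic fluoride desilylation frees the hindered C1 alcohol without base, so the equatorial bromide (no antiperiplanar H) is untouched.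

Step 10
Reactants: 12 bromo decalinol
Product: 13 (4aR,6S,8aS)-6-bromo-5,5,8a-trimethyl-trans-decalin-1-one
Conditions: Dess–Martin periodinane, CH2Cl2, rt
Reagents that add atoms: none
Why: Dess–Martin oxidation converts the hindered secondary alcohol into the ketone under neutral conditions that no stereocentre or the bromide responds to.

Step 11
Reactants: 13 bromo decalin-1-one
Product: 14 (5aS,7S,9aS)-7-bromo-6,6,9a-trimethyloctahydro-1-benzoxepin-2(3H)-one
Conditions: mCPBA (3 equiv), CH2Cl2, rt, 48–72 h, dark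
Reagents that add atoms: 3-chloroperoxybenzoic acid, OOC(=O)c1cccc(Cl)c1
Why: In the Baeyer–Villiger oxidation the fully substituted C8a migrates in preference to CH2 and with retention, which creates the tertiary C9a–O bond and the seven-membered ring in one stereospecific step.

Step 12
Reactants: 14 ε-lactone
Product: 15 (5aS,7S,9aS)-7-bromo-6,6,9a-trimethyl-4,5,5a,6,7,8,9,9a-octahydro-1-benzoxepin-2-yl diphenyl phosphate
Conditions: KHMDS, (PhO)2P(O)Cl, THF/HMPA, −78 °C
Reagents that add atoms: diphenyl chlorophosphate, O=P(Cl)(Oc1ccccc1)Oc1ccccc1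
Why: Kinetic lactone enolisation with in situ O-phosphorylation gives the ketene acetal phosphate, and at −78 °C the remote hindered bromide does not react.

Step 13
Reactants: 15 ketene acetal phosphate
Product: 16 methyl (5aS,7S,9aS)-7-bromo-6,6,9a-trimethyl-4,5,5a,6,7,8,9,9a-octahydro-1-benzoxepine-2-carboxylate
Conditions: Pd(PPh3)4 (10 mol %), CO (1 atm), MeOH, Et3N, DMF, 50 °C
Reagents that add atoms: carbon monoxide, [C-]#[O+]; methanol, CO
Why: Pd(0)-catalysed alkoxycarbonylation inserts into the activated C(sp2)–O phosphate bond far faster than into the unactivated neopentyl C–Br bond and adds the one missing carbon (the future CH2Br).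

Step 14
Reactants: 16 α-alkoxy acrylate
Product: 17 [(5aS,7S,9aS)-7-bromo-6,6,9a-trimethyl-4,5,5a,6,7,8,9,9a-octahydro-1-benzoxepin-2-yl]methanol
Conditions: DIBAL-H (2.5 equiv), CH2Cl2, −78 °C; Rochelle salt
Reagents that add atoms: none
Why: DIBAL-H 1,2-reduction takes the conjugated ester to the allylic alcohol without touching the enol ether or the alkyl bromide.

Step 15
Reactants: 17 enol-ether allylic alcohol
Product: 18 (5aS,7S,9aS)-7-bromo-2-{[(tert-butyldimethylsilyl)oxy]methyl}-6,6,9a-trimethyl-4,5,5a,6,7,8,9,9a-octahydro-1-benzoxepine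
Conditions: TBSCl, imidazole, DMF, 0 °C → rt
Reagents that add atoms: tert-butyldimethylsilyl chloride, CC(C)(C)[Si](C)(C)Cl
Why: Silylation under basic conditions protects the primary alcohol while keeping the acid-sensitive enol ether intact.

Step 16
Reactants: 18 silyl-protected cyclic enol ether
Product: 20 (2S,3R,5aS,7S,9aS)-7-bromo-2-{[(tert-butyldimethylsilyl)oxy]methyl}-6,6,9a-trimethyldecahydro-1-benzoxepin-3-ol, via alkylborane 19 (not isolated)
Conditions: BH3·THF, THF, 0 °C → rt; then 3 M NaOH, 30 % H2O2, 0 °C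
Reagents that add atoms: borane–THF, B.C1CCOC1 (boron in 19 only); hydrogen peroxide, OO
Why: In this Brown hydroboration–oxidation boron goes to C3 (β to the ring oxygen), and syn addition occurs on the exposed face of the chair-like oxepene, whose carbocycle and axial C9a methyl lie under the enol-ether plane, so H-2 ends anti to that methyl as in the target.

Step 17
Reactants: 20 oxepan-3-ol
Product: 21 (2S,5aS,7S,9aS)-7-bromo-2-{[(tert-butyldimethylsilyl)oxy]methyl}-6,6,9a-trimethyloctahydro-1-benzoxepin-3(2H)-one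
Conditions: Dess–Martin periodinane, pyridine, CH2Cl2, 0 °C → rt
Reagents that add atoms: none
Why: Buffered Dess–Martin oxidation gives the α-alkoxy ketone without enolisation, so C2 is not epimerised and the β-silyloxy group is not eliminated.

Step 18
Reactants: 21 oxepan-3-one
Product: 22 (2R,5aS,7S,9aS)-7-bromo-2-{[(tert-butyldimethylsilyl)oxy]methyl}-6,6,9a-trimethyl-3-methylidenedecahydro-1-benzoxepine
Conditions: Cp2TiMe2 (3 equiv), toluene, 70 °C, dark
Reagents that add atoms: dimethyltitanocene, C[Ti](C)(C1C=CC=C1)C1C=CC=C1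
Why: The Petasis methylenation proceeds through a non-basic titanium carbene and an oxatitanacyclobutane, so the epimerisable C2 centre is preserved (the descriptor changes only through CIP ranking).

Step 19
Reactants: 22 methylidene silyl ether
Product: 23 [(2R,5aS,7S,9aS)-7-bromo-6,6,9a-trimethyl-3-methylidenedecahydro-1-benzoxepin-2-yl]methanol
Conditions: HF·pyridine, pyridine, THF, 0 °C → rt
Reagents that add atoms: none
Why: Buffered fluoride desilylation removes the primary TBS group quickly without isomerising the exocyclic alkene or ionising the allylic ether.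

Step 20
Reactants: 23 primary alcohol
Product: 24 (2R,5aS,7S,9aS)-7-bromo-2-(bromomethyl)-6,6,9a-trimethyl-3-methylidenedecahydro-1-benzoxepine
Conditions: CBr4, PPh3, CH2Cl2, 0 °C
Reagents that add atoms: carbon tetrabromide, BrC(Br)(Br)Br
Why: The Appel reaction on an unhindered primary, merely homoallylic alcohol is a fast SN2 process that touches no stereocentre.

Step 21
Reactants: 24 dibromo methylidene oxepane
Product: 25 (2R,4R,5aS,7S,9aS)-7-bromo-2-(bromomethyl)-6,6,9a-trimethyl-3-methylidenedecahydro-1-benzoxepin-4-ol (target)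
Conditions: SeO2 (0.5 equiv), t-BuOOH (3 equiv), CH2Cl2, 0 °C → rt
Reagents that add atoms: selenium dioxide, O=[Se]=O; tert-butyl hydroperoxide, CC(C)(C)OO
Why: In the Sharpless–Umbreit allylic hydroxylation (ene reaction, then [2,3]-shift) the C4 methylene reacts rather than the inductively deactivated C2–H, which allylic strain holds near the alkene plane, and oxygen arrives suprafacially on the face opposite CH2Br and the C9a methyl, giving 4R.

## Compound list
1 | 2-methylcyclohexane-1,3-dione | CC1C(=O)CCCC1=O | starting material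
2 | methyl vinyl ketone | C=CC(C)=O | starting material
3 | 2-methyl-2-(3-oxobutyl)cyclohexane-1,3-dione | CC(=O)CCC1(C)C(=O)CCCC1=O | intermediate
4 | (S)-Wieland–Miescher ketone | O=C1CCCC2=CC(=O)CC[C@]12C | intermediate
5 | (1S,8aS)-1-hydroxy-8a-methyl-1,2,3,4,8,8a-hexahydronaphthalen-6(7H)-one | O[C@H]1CCCC2=CC(=O)CC[C@]12C | intermediate
6 | TBS ether of 5 | CC(C)(C)[Si](C)(C)O[C@H]1CCCC2=CC(=O)CC[C@]12C | intermediate
7 | 5-[(phenylsulfanyl)methyl] derivative of 6 | CC(C)(C)[Si](C)(C)O[C@H]1CCCC2=C(CSc3ccccc3)C(=O)CC[C@]12C | intermediate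
8 | lithium C5(6)-enolate, trans-fused, 5-methyl | CC(C)(C)[Si](C)(C)O[C@H]1CCC[C@H]2C(C)=C(O[Li])CC[C@]12C | intermediate (not isolated)
9 | (1S,4aR,8aS)-1-(TBSO)-5,5,8a-trimethyl-trans-decalin-6-one | CC(C)(C)[Si](C)(C)O[C@H]1CCC[C@H]2C(C)(C)C(=O)CC[C@]12C | intermediate
10 | (1S,4aS,6R,8aS)-1-(TBSO)-5,5,8a-trimethyl-trans-decalin-6-ol (axial OH) | CC(C)(C)[Si](C)(C)O[C@H]1CCC[C@H]2C(C)(C)[C@H](O)CC[C@]12C | intermediate
11 | (1S,4aR,6S,8aS)-6-bromo-1-(TBSO)-5,5,8a-trimethyl-trans-decalin (equatorial Br) | CC(C)(C)[Si](C)(C)O[C@H]1CCC[C@H]2C(C)(C)[C@@H](Br)CC[C@]12C | intermediate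
12 | (1S,4aR,6S,8aS)-6-bromo-5,5,8a-trimethyl-trans-decalin-1-ol | O[C@H]1CCC[C@H]2C(C)(C)[C@@H](Br)CC[C@]12C | intermediate
13 | (4aR,6S,8aS)-6-bromo-5,5,8a-trimethyl-trans-decalin-1-one | O=C1CCC[C@H]2C(C)(C)[C@@H](Br)CC[C@]12C | intermediate
14 | (5aS,7S,9aS)-7-bromo-6,6,9a-trimethyloctahydro-1-benzoxepin-2(3H)-one | O=C1CCC[C@H]2C(C)(C)[C@@H](Br)CC[C@]2(C)O1 | intermediate
15 | ketene acetal diphenyl phosphate of 14 | O=P(Oc1ccccc1)(Oc1ccccc1)OC1=CCC[C@H]2C(C)(C)[C@@H](Br)CC[C@]2(C)O1 | intermediate
16 | methyl 2-carboxylate of the 2,3-unsaturated oxepene | COC(=O)C1=CCC[C@H]2C(C)(C)[C@@H](Br)CC[C@]2(C)O1 | intermediate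
17 | 2-(hydroxymethyl) oxepene | OCC1=CCC[C@H]2C(C)(C)[C@@H](Br)CC[C@]2(C)O1 | intermediate
18 | 2-(TBSOCH2) oxepene | CC(C)(C)[Si](C)(C)OCC1=CCC[C@H]2C(C)(C)[C@@H](Br)CC[C@]2(C)O1 | intermediate
19 | C3 alkylborane (B and H-2 syn, anti to the C9a methyl) | B[C@@H]1CC[C@H]2C(C)(C)[C@@H](Br)CC[C@]2(C)O[C@H]1CO[Si](C)(C)C(C)(C)C | intermediate (not isolated)
20 | (2S,3R,5aS,7S,9aS)-7-bromo-2-(TBSOCH2)-6,6,9a-trimethyldecahydro-1-benzoxepin-3-ol | O[C@@H]1CC[C@H]2C(C)(C)[C@@H](Br)CC[C@]2(C)O[C@H]1CO[Si](C)(C)C(C)(C)C | intermediate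
21 | (2S,5aS,7S,9aS)-7-bromo-2-(TBSOCH2)-6,6,9a-trimethyloctahydro-1-benzoxepin-3(2H)-one | O=C1CC[C@H]2C(C)(C)[C@@H](Br)CC[C@]2(C)O[C@H]1CO[Si](C)(C)C(C)(C)C | intermediate
22 | (2R,5aS,7S,9aS)-7-bromo-2-(TBSOCH2)-6,6,9a-trimethyl-3-methylidenedecahydro-1-benzoxepine | C=C1CC[C@H]2C(C)(C)[C@@H](Br)CC[C@]2(C)O[C@H]1CO[Si](C)(C)C(C)(C)C | intermediate
23 | [(2R,5aS,7S,9aS)-7-bromo-6,6,9a-trimethyl-3-methylidenedecahydro-1-benzoxepin-2-yl]methanol | C=C1CC[C@H]2C(C)(C)[C@@H](Br)CC[C@]2(C)O[C@H]1CO | intermediate
24 | (2R,5aS,7S,9aS)-7-bromo-2-(bromomethyl)-6,6,9a-trimethyl-3-methylidenedecahydro-1-benzoxepine | C=C1CC[C@H]2C(C)(C)[C@@H](Br)CC[C@]2(C)O[C@H]1CBr | intermediate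
25 | (2R,4R,5aS,7S,9aS)-7-bromo-2-(bromomethyl)-6,6,9a-trimethyl-3-methylidenedecahydro-1-benzoxepin-4-ol | C=C1[C@H](O)C[C@H]2C(C)(C)[C@@H](Br)CC[C@]2(C)O[C@H]1CBr | target

## Summary
Total step count: 21. Longest linear sequence: 21 steps (fully linear from 1 and 2).

**Step 8 (Appel inversion at the neopentyl C6).** The SN2 displacement is slow. E2 to the Δ6 olefin and a 1,2-methyl shift from the axial oxyphosphonium ion compete with it. The fallback avoids substitution at this carbon altogether. It sets out from ketone 9 and comes back at bromide 11. Ketone 9 is treated with (PhO)3P/Br2/Et3N (CH2Cl2, −60 °C → reflux) to give the vinyl bromide F1. This is reduced by radical hydrogen-atom-transfer hydrogenation (Mn(dpm)3 cat., PhSiH3, t-BuOOH, i-PrOH, rt). H• adds to C7, and the α-bromo radical at C6 takes its hydrogen from the axial direction. The halogen is therefore kept and ends in the more stable equatorial position.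

**Step 16 (hydroboration of the enol ether).** Facial selectivity may be only moderate, and the β-alkoxyborane can eliminate. The fallback sets out from 18 and comes back at 20. Enol ether 18 is epoxidised with dimethyldioxirane (CH2Cl2/acetone, −78 → 0 °C) on the same exposed face, giving the 2,3-epoxide F2. The epoxide is opened at the acetal carbon C2 with DIBAL-H (CH2Cl2, −78 °C). Aluminium binds the oxirane oxygen and delivers hydride from that same face, so H-2 and the C3–OH are again syn and no organoborane is involved.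

**Step 21 (SeO2 allylic hydroxylation).** Oxygen may be delivered to the wrong face of C4, over-oxidation may occur, or C2–H may react. The fallback sets out from 24 and comes back at 25. The crude SeO2 product, including the C4 epimer F3, is oxidised with Dess–Martin periodinane to the α-methylene ketone F4. This is reduced under Luche conditions (NaBH4, CeCl3·7H2O, MeOH, −78 °C). Hydride now enters from the face that the electrophilic oxidant preferred. The carbinol configuration obtained is therefore the opposite of the one SeO2 gave, which converts F3 material into 25.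

## Further compounds
F1 | step 8 | (1S,4aR,8aS)-6-bromo-1-[(tert-butyldimethylsilyl)oxy]-5,5,8a-trimethyl-1,2,3,4,4a,5,8,8a-octahydronaphthalene (vinyl bromide) | CC(C)(C)[Si](C)(C)O[C@H]1CCC[C@H]2C(C)(C)C(Br)=CC[C@]12C
F2 | step 16 | 2,3-epoxide of 18, oxirane oxygen on the face anti to the C9a methyl | CC(C)(C)[Si](C)(C)OC[C@@]12O[C@@H]1CC[C@H]3C(C)(C)[C@@H](Br)CC[C@]3(C)O2
F3 | step 21 | (2R,4S,5aS,7S,9aS)-7-bromo-2-(bromomethyl)-6,6,9a-trimethyl-3-methylidenedecahydro-1-benzoxepin-4-ol (C4 epimer of 25) | C=C1[C@@H](O)C[C@H]2C(C)(C)[C@@H](Br)CC[C@]2(C)O[C@H]1CBr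
F4 | step 21 | (2R,5aS,7S,9aS)-7-bromo-2-(bromomethyl)-6,6,9a-trimethyl-3-methylideneoctahydro-1-benzoxepin-4(5H)-one | C=C1C(=O)C[C@H]2C(C)(C)[C@@H](Br)CC[C@]2(C)O[C@H]1CBr
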